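**Design of a synthesis of quercetin 3',4'-bis(hydrogen sulfate) (15)**

## The problem

The target, 15, is quercetin carrying hydrogen sulfate esters on both oxygens of its catechol (ring B, O3' and O4') and free hydroxyls at C3, C5 and C7. The skeleton is a flat 2-arylchromen-4-one: ring A (oxygenated at C5 and C7) is fused to the pyranone ring C across the C4a–C8a bond, and ring B is attached at C2. There is no stereocentre, so nothing has to be controlled in three dimensions; the only geometric question arises in an open-chain precursor, where the carboxyl must lie cis to the aryloxy group. The real task is to place two sulfates on two of five hydroxyls, so O3, O5 and O7 need one kind of mask and O3' and O4' another that can be removed while the first stays. Aryl sulfate monoesters are anionic, water-soluble and cleaved by aqueous acid and by Lewis acids, so they must be installed at the penultimate stage and the last deprotection must be neutral; hydrogenolysis of benzyl ethers meets that condition. Two sulfates on neighbouring oxygens add a difficulty, because the first anion retards the second esterification. The oxygen at C3 is best brought in at the correct oxidation level, since a late oxidation of C3 would have to spare five ether groups. The feature that invites the key step is ring A itself: C4a lies ortho to the ring oxygen O1 (on C8a) and ortho and para to the C5 and C7 oxygens of a phloroglucinol-type ring, so it is the most nucleophilic carbon available to an acyl cation held through O1–C2=C3, and in a 3,5-dioxygenated phenoxy group the two carbons ortho to O1 are equivalent.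

## Retrosynthesis

**15 to 14.** The three O–benzyl bonds at O3, O5 and O7 are cut last. Benzyl is the one group on these oxygens that leaves under neutral conditions harmless to a sulfate monoester; acid-labile or fluoride-labile groups would endanger the S–O bonds or would not survive the acidic ring closure earlier on. Precursor 14 is the tri-O-benzyl ether of the target. The forward reaction must remove three benzyl groups, including the chelated one at O5, without reducing the C2–C3 double bond.

**14 to 13.** Both S–O bonds are cut, which leads to catechol 13 (3,5,7-tri-O-benzylquercetin). Its only free hydroxyls are the two that must be sulfated, so the problem of site selectivity is moved entirely into the protecting-group pattern. The forward step only has to go to completion on both neighbouring oxygens.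

**13 to 12.** The two O–allyl bonds of ring B are cut. Allyl ethers are chosen over acyl groups because they are indifferent to the ester enolate, phenoxide and hydroxide used earlier. They are chosen over acetals because they survive the anhydrous acid of the ring closure. Zerovalent palladium removes them without touching benzyl ethers. The price is an electron-rich ring B in the key step, which is acceptable for the reasons given there.

**12 to 10 (key disconnection).** The C4–C4a bond is cut, opening ring C to acrylic acid 10, in which the carboxyl is tethered to ring A through C3=C2–O1. The neighbouring cut at O1–C2 would require a ring A ketone in which one of three phloroglucinol oxygens is differentiated from the others. The cut at C4–C4a uses a symmetrical phenol and needs no such differentiation. Precursor 10 has one ring fewer and is assembled from three simple pieces. The forward reaction must activate the acid without harming benzyl or allyl ethers and must have the carboxyl cis to the aryloxy group, or be able to reach that geometry.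

**10 to 9.** The acid is traced to methyl ester 9. A methyl ester is preferred to an acid-labile ester because saponification generates no carbocation next to the highly nucleophilic ring A. The forward step must hydrolyse the ester without displacing the aryloxy group.

**9 to 7 and 8.** The vinyl C2–O1 bond is cut to give enol triflate 7 and 3,5-bis(benzyloxy)phenol 8, a catalogue compound that delivers ring A complete with both benzyl ethers. Building this bond by conjugate addition of 8 to an alkyne would be simpler, but an alkyne cannot carry the C3 oxygen. The forward reaction is an addition–elimination at a fully substituted carbon and is the most demanding step before the ring closure.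

**7 to 6.** The O–S bond is cut to give β-keto ester 6. The forward step must sulfonylate on oxygen and, through a metal chelate, place the triflyloxy group cis to the ester.

**6 to 3 and 4.** The C2–C3 bond is cut in a Claisen sense, leading to acid 3 (activated in the flask as acyl imidazolide 5) and methyl benzyloxyacetate 4, also a catalogue compound. This cut brings in O3 already benzylated and at the right oxidation level. An aldol-type union would need an extra oxidation.

**3 to 1.** The two allyl ether bonds are cut to give 3,4-dihydroxybenzoic acid 1; allyl ester 2 appears only in passing.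

## Roads not taken

**Alternative 1:** Both ring A and ring C are opened (C4a–C5 and O1–C2), leading to the acyclic methyl 8-benzyloxy-9-aryl-3,5,7,9-tetraoxononanoate A2.
- Forward key step: Mg(OMe)2 would induce a Claisen-type attack of chain carbon 6 on the ester carbon, aromatisation to an acylphloroglucinol, and condensation of the new C8a hydroxyl with the aroyl ketone to give chromenone A1.
- Merits: two rings and two bonds form in one operation, the C3 oxygen is in place, and neither an electrophilic aromatic substitution nor a hindered vinylic substitution is needed. In ring-forming economy it is better than the chosen plan.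
- Weak points: A2 must be built by successive acylations of polyanions and has four enolisable positions, the most acidic being the benzyloxy-bearing C8. An aldol mode of folding (a resorcylate) and early closure of the 5,7,9-triketone segment to a γ-pyranone would compete with the desired mode. A1 emerges with free O5 and O7, which would have to be benzylated (the chelated O5 reluctantly) before the acetals are removed, so about four operations follow the key step against three in the chosen plan.
- Comparison: the chosen plan buys ring A ready-made as 8, handles only isolable non-polyanionic intermediates, and is shorter overall.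

**Alternative 2:** Ring A is removed entirely (C5–C6, C7–C8 and C4a–C5), leaving the pyranonyl diazomethyl ketone A4 and (triisopropylsilyloxy)acetylene A5.
- Forward key step: irradiation of A4 would trigger a Wolff rearrangement to a vinylketene, which adds A5 in a [2+2] sense; heating opens the cyclobutenone and closes the six-membered ring onto the pyranone carbon that becomes C4a (Danheiser benzannulation), giving A3.
- Merits: conditions are neutral, the regiochemistry is fixed by the polarisation of A5, ring C with its C2 aryl and C3 oxygen is complete beforehand, and no alkene geometry is at issue. In avoiding acid it is better than the chosen plan.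
- Weak points: the differentiation of O5 (free) from O7 (silylated) in A3 is of no value, because both end as hydroxyls and need the same mask. A4 requires a trisubstituted 4-pyranone carboxylic acid and acylation of a diazoalkane. The γ-pyranone and aryl ketone chromophores may absorb competitively with the diazo group. A5 is moisture-sensitive. Desilylation, double benzylation, acetal removal, sulfation and hydrogenolysis would still follow.
- Comparison: the chosen plan has a ring A that costs no steps and a three-step endgame.

**Alternative 3:** Three bonds of ring C are cut (C4a–C4, C4–C3 and O1–C2), giving 2-iodo-3,5-bis(benzyloxy)phenol A7, carbon monoxide A9 and 4-ethynyl-1,2-bis(methoxymethoxy)benzene A8.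
- Forward key step: PdCl2(PPh3)2 in diethylamine would couple the three in a carbonylative Sonogashira reaction, and the phenol would then add to the ynone in the 6-endo mode to give flavone A6.
- Merits: this is the most convergent of the four plans, it is catalytic, and it avoids both the hindered vinylic substitution and acid. In convergence and in the reliability of the carbon–carbon bond formation it is at least equal to the chosen plan and probably better; the overall step count is comparable.
- Weak points: A6 has no oxygen at C3, so the flavonol would have to be made later by oxidation at C3 in the presence of benzyl ethers and acetals, followed by O-benzylation. A7 requires iodination ortho rather than para to the hydroxyl. Its doubly ortho-substituted, electron-rich C–I bond should add slowly to zerovalent palladium. Closure in the 5-exo mode to an aurone is a known competitor.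
- Comparison: in the chosen plan the C3 oxygen arrives from 4 at the correct oxidation level, ring A needs no halogenation, and no toxic gas is used.

Key step: step 6

Assumption: the sulfate monoesters 14 and 15 are written as neutral hydrogen sulfates, as the target is drawn; in the flask they would be handled as pyridinium or sodium salts, which differ from these formulas only in the counter-ion.

## Route

**Step 1**
Reactants: 1 3,4-dihydroxybenzoic acid
Product: 3 3,4-bis(allyloxy)benzoic acid, via allyl 3,4-bis(allyloxy)benzoate 2 (not isolated)
Conditions: allyl bromide, K2CO3, DMF, 60 °C; then aq. NaOH, MeOH, 60 °C; HCl to pH 2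
Reagents that add atoms: allyl bromide, C=CCBr; sodium hydroxide (oxygen of the regenerated carboxyl), [Na+].[OH-]
Why: Williamson O-alkylation of both phenols and the carboxylate, followed by saponification of the allyl ester; aryl allyl ethers are inert to hydroxide, so only the ester should be cleaved.

**Step 2**
Reactants: 3 3,4-bis(allyloxy)benzoic acid; 4 methyl 2-(benzyloxy)acetate
Product: 6 methyl 2-(benzyloxy)-3-[3,4-bis(allyloxy)phenyl]-3-oxopropanoate (racemic, enolisable), via 1-[3,4-bis(allyloxy)benzoyl]imidazole 5 (not isolated)
Conditions: 3, CDI, THF, 23 °C; added to the enolate of 4 (2.2 equiv; LiN(SiMe3)2, THF, −78 °C), −78 → −40 °C; AcOH quench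
Reagents that add atoms: none
Why: Crossed Claisen-type C-acylation of a lithium ester enolate by an acyl imidazolide that cannot enolise; the second equivalent of enolate deprotonates the more acidic product and so should prevent over-acylation, and allyl and benzyl ethers are inert at low temperature.

**Step 3**
Reactants: 6 methyl 2-(benzyloxy)-3-[3,4-bis(allyloxy)phenyl]-3-oxopropanoate
Product: 7 methyl (E)-2-(benzyloxy)-3-[3,4-bis(allyloxy)phenyl]-3-(trifluoromethanesulfonyloxy)acrylate
Conditions: NaH, CH2Cl2, 0 °C; Tf2O, −78 → 0 °C
Reagents that add atoms: trifluoromethanesulfonic anhydride, O=S(=O)(OS(=O)(=O)C(F)(F)F)C(F)(F)F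
Why: O-Sulfonylation of a β-keto ester enolate; the sodium chelate between the enolate oxygen and the ester carbonyl should place the triflyloxy group cis to the ester, which is E by the sequence rules because benzyloxy outranks the ester carbon.

**Step 4**
Reactants: 7 methyl (E)-2-(benzyloxy)-3-[3,4-bis(allyloxy)phenyl]-3-(trifluoromethanesulfonyloxy)acrylate; 8 3,5-bis(benzyloxy)phenol
Product: 9 methyl (E)-2-(benzyloxy)-3-[3,5-bis(benzyloxy)phenoxy]-3-[3,4-bis(allyloxy)phenyl]acrylate
Conditions: Cs2CO3, MeCN, 23 → 50 °C
Reagents that add atoms: none
Why: Nucleophilic vinylic substitution by addition–elimination: the phenoxide adds to the β-carbon of the vinylogous mixed anhydride and the resulting ester enolate expels triflate, which should carry the geometry over largely with retention. A geometric mixture would still be usable, because step 6 equilibrates the alkene.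

**Step 5**
Reactants: 9 methyl (E)-2-(benzyloxy)-3-[3,5-bis(benzyloxy)phenoxy]-3-[3,4-bis(allyloxy)phenyl]acrylate
Product: 10 (E)-2-(benzyloxy)-3-[3,5-bis(benzyloxy)phenoxy]-3-[3,4-bis(allyloxy)phenyl]acrylic acid
Conditions: LiOH, THF/H2O, 45 °C; then 1 M HCl to pH 3–4, 0 °C
Reagents that add atoms: lithium hydroxide (oxygen of the new carboxyl), [Li+].[OH-]
Why: Saponification of a 3-aryloxyacrylate, the usual prelude to chromone-forming cyclisations; alcohol is left out of the solvent so that no alkoxide can displace the aryloxy group, and cold, mild acidification should spare the enol ether.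

**Step 6**
Reactants: 10 (E)-2-(benzyloxy)-3-[3,5-bis(benzyloxy)phenoxy]-3-[3,4-bis(allyloxy)phenyl]acrylic acid
Product: 12 3,5,7-tris(benzyloxy)-2-[3,4-bis(allyloxy)phenyl]chromen-4-one, via mixed trifluoroacetic anhydride 11 (not isolated)
Conditions: (CF3CO)2O, CH2Cl2, 0 → 23 °C
Reagents that add atoms: none
Why: Trifluoroacetic anhydride converts acid 10 into mixed anhydride 11, which reacts as, or ionises to, an acylium ion conjugated with the enol ether; the ring A carbon ortho to O1 and ortho and para to the two benzyloxy groups attacks it, and loss of a proton restores aromaticity. The closest known reaction type is the acid-mediated cyclisation of 3-aryloxyacrylic and 3-aryloxycinnamic acids to chromones and flavones (Ruhemann-type synthesis), an intramolecular Friedel–Crafts acylation. Ring C closes as a six-membered ring by electrophilic aromatic substitution, with the new carbonyl exocyclic to the bond formed (C4–C4a). No stereocentre is created. The step needs selectivity between sites: the two carbons ortho to O1 are equivalent by the symmetry of the 3,5-bis(benzyloxy)phenoxy ring, the third ring A carbon cannot reach the acyl carbon, and ring B could only close a strained five-membered indenone at a carbon activated by a single para oxygen, so the triply oxygen-activated ring A should win. The E geometry (carboxyl cis to aryloxy) comes from chelate-derived triflate 7; should some Z acid be present, reversible protonation of the push–pull enol ether at C3 by the trifluoroacetic acid formed would allow rotation to the reactive isomer. Benzyl and allyl ethers should tolerate the anhydrous medium, which contains no Lewis acid, at 0–23 °C.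

**Step 7**
Reactants: 12 3,5,7-tris(benzyloxy)-2-[3,4-bis(allyloxy)phenyl]chromen-4-one
Product: 13 3,5,7-tris(benzyloxy)-2-(3,4-dihydroxyphenyl)chromen-4-one
Conditions: Pd(PPh3)4 (5 mol %), morpholine, THF, 23 °C, under argon
Reagents that add atoms: none
Why: Palladium-catalysed allyl transfer (Tsuji–Trost-type deallylation): zerovalent palladium ionises each aryl allyl ether to a π-allyl complex and the phenoxide, and morpholine captures the allyl group; benzyl ethers and the chromenone do not react.

**Step 8**
Reactants: 13 3,5,7-tris(benzyloxy)-2-(3,4-dihydroxyphenyl)chromen-4-one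
Product: 14 3,5,7-tris(benzyloxy)-2-[3,4-bis(sulfooxy)phenyl]chromen-4-one
Conditions: SO3·pyridine (10 equiv), pyridine, 50 °C; then Na+ exchange resin
Reagents that add atoms: sulfur trioxide–pyridine complex, [O-]S(=O)(=O)[n+]1ccccc1
Why: O-Sulfation of phenols by a sulfur trioxide–amine complex; only the two catechol hydroxyls are free, and excess reagent with gentle heating is meant to drive the second esterification, which the neighbouring anion slows. Exchange to the sodium salt removes pyridinium, which would retard the next step.

**Step 9**
Reactants: 14 3,5,7-tris(benzyloxy)-2-[3,4-bis(sulfooxy)phenyl]chromen-4-one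
Product: 15 3,5,7-trihydroxy-2-[3,4-bis(sulfooxy)phenyl]chromen-4-one (quercetin 3',4'-bis(hydrogen sulfate))
Conditions: H2 (1 atm), Pd/C, MeOH/THF/H2O, 23 °C
Reagents that add atoms: none
Why: Hydrogenolysis of benzyl aryl ethers over palladium; the medium stays neutral, so the sulfate monoesters (as sodium salts) should not hydrolyse, and at one atmosphere the tetrasubstituted, conjugated C2–C3 double bond should not be reduced.

## Compound list

1 | 3,4-dihydroxybenzoic acid | OC(=O)c1ccc(O)c(O)c1 | starting material
2 | allyl 3,4-bis(allyloxy)benzoate | C=CCOC(=O)c1ccc(OCC=C)c(OCC=C)c1 | intermediate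
3 | 3,4-bis(allyloxy)benzoic acid | OC(=O)c1ccc(OCC=C)c(OCC=C)c1 | intermediate
4 | methyl 2-(benzyloxy)acetate | COC(=O)COCc1ccccc1 | starting material
5 | 1-[3,4-bis(allyloxy)benzoyl]imidazole | O=C(c1ccc(OCC=C)c(OCC=C)c1)n1ccnc1 | intermediate
6 | methyl 2-(benzyloxy)-3-[3,4-bis(allyloxy)phenyl]-3-oxopropanoate (racemic) | COC(=O)C(OCc1ccccc1)C(=O)c1ccc(OCC=C)c(OCC=C)c1 | intermediate
7 | methyl (E)-2-(benzyloxy)-3-[3,4-bis(allyloxy)phenyl]-3-(trifluoromethanesulfonyloxy)acrylate | COC(=O)/C(OCc1ccccc1)=C(\OS(=O)(=O)C(F)(F)F)c1ccc(OCC=C)c(OCC=C)c1 | intermediate
8 | 3,5-bis(benzyloxy)phenol | Oc1cc(OCc2ccccc2)cc(OCc2ccccc2)c1 | starting material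
9 | methyl (E)-2-(benzyloxy)-3-[3,5-bis(benzyloxy)phenoxy]-3-[3,4-bis(allyloxy)phenyl]acrylate | COC(=O)/C(OCc1ccccc1)=C(\Oc1cc(OCc2ccccc2)cc(OCc2ccccc2)c1)c1ccc(OCC=C)c(OCC=C)c1 | intermediate
10 | (E)-2-(benzyloxy)-3-[3,5-bis(benzyloxy)phenoxy]-3-[3,4-bis(allyloxy)phenyl]acrylic acid | O=C(O)/C(OCc1ccccc1)=C(\Oc1cc(OCc2ccccc2)cc(OCc2ccccc2)c1)c1ccc(OCC=C)c(OCC=C)c1 | intermediate
11 | (E)-2-(benzyloxy)-3-[3,5-bis(benzyloxy)phenoxy]-3-[3,4-bis(allyloxy)phenyl]acrylic trifluoroacetic anhydride | O=C(OC(=O)C(F)(F)F)/C(OCc1ccccc1)=C(\Oc1cc(OCc2ccccc2)cc(OCc2ccccc2)c1)c1ccc(OCC=C)c(OCC=C)c1 | intermediate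
12 | 3,5,7-tris(benzyloxy)-2-[3,4-bis(allyloxy)phenyl]chromen-4-one | O=c1c(OCc2ccccc2)c(-c2ccc(OCC=C)c(OCC=C)c2)oc2cc(OCc3ccccc3)cc(OCc3ccccc3)c12 | intermediate
13 | 3,5,7-tris(benzyloxy)-2-(3,4-dihydroxyphenyl)chromen-4-one | O=c1c(OCc2ccccc2)c(-c2ccc(O)c(O)c2)oc2cc(OCc3ccccc3)cc(OCc3ccccc3)c12 | intermediate
14 | 3,5,7-tris(benzyloxy)-2-[3,4-bis(sulfooxy)phenyl]chromen-4-one | O=c1c(OCc2ccccc2)c(-c2ccc(OS(=O)(=O)O)c(OS(=O)(=O)O)c2)oc2cc(OCc3ccccc3)cc(OCc3ccccc3)c12 | intermediate
15 | 3,5,7-trihydroxy-2-[3,4-bis(sulfooxy)phenyl]chromen-4-one | O=c1c(O)c(-c2ccc(OS(=O)(=O)O)c(OS(=O)(=O)O)c2)oc2cc(O)cc(O)c12 | target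

## Step count and risks

Total step count: 9. Longest linear sequence: 9 steps (1 to 15); 4 and 8 enter as purchased materials.

**Step 6 (key step).** The ring closure may be slower than acid-induced degradation: cleavage of the aryl enol ether after protonation at C3 (loss of ring A as the phenol), loss of the peri 5-O-benzyl group, or intermolecular trifluoroacetylation of ring A. The reason is that the acyl carbon is conjugated with two donor oxygens, so the acylium ion is stabilised and less electrophilic than usual. The fallback closes the same C4–C4a bond with reversed polarity and sets out from 8 and 7. Iodination of 8 ortho to the hydroxyl with N-iodosuccinimide would give 2-iodo-3,5-bis(benzyloxy)phenol F1. Its cesium salt would displace the triflate of 7 as in step 4 to give methyl (E)-2-(benzyloxy)-3-[3,5-bis(benzyloxy)-2-iodophenoxy]-3-[3,4-bis(allyloxy)phenyl]acrylate F2. Iodine–magnesium exchange with iPrMgCl·LiCl in THF at −40 °C and attack of the aryl Grignard on the cis methyl ester (Parham-type cyclisation) would give 12, where the route is rejoined. No acid is involved, and the chromenone formed is a vinylogous ester that should not take up a second equivalent.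

**Step 4.** The phenoxide may attack sulfur instead of carbon (sulfonyl transfer, which returns the enolate of 6), or react through a ring carbon ortho or para to its oxygen. The reason is that the β-carbon of 7 is fully substituted and is made less electrophilic by the α-benzyloxy and the para-allyloxy donors. The fallback uses an aldehyde as the activating group and chloride as the leaving group, and sets out from 6. Saponification and decarboxylation (aqueous NaOH, then acid and gentle warming) would give 2-(benzyloxy)-1-[3,4-bis(allyloxy)phenyl]ethan-1-one F3. Vilsmeier–Haack chloroformylation (POCl3, DMF) would give 2-(benzyloxy)-3-chloro-3-[3,4-bis(allyloxy)phenyl]acrylaldehyde F4. Phenol 8 with K2CO3 in DMF would displace the chloride to give 2-(benzyloxy)-3-[3,5-bis(benzyloxy)phenoxy]-3-[3,4-bis(allyloxy)phenyl]acrylaldehyde F5. Pinnick oxidation (NaClO2, NaH2PO4, 2-methyl-2-butene) would give acid 10, where the route is rejoined. F4, F5 and the acid so obtained would be geometric mixtures, which step 6 tolerates.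

**Step 8.** Sulfation may stop at the monosulfate, because the first sulfate anion repels the incoming reagent and shields the neighbouring hydroxyl. The fallback introduces both sulfates as neutral diesters and sets out from 13. 2,2,2-Trichloroethyl chlorosulfate with Et3N and DMAP in THF would give 3,5,7-tris(benzyloxy)-2-{3,4-bis[(2,2,2-trichloroethoxy)sulfonyloxy]phenyl}chromen-4-one F6, which can be purified on silica. Reductive removal of the trichloroethyl groups with Zn and ammonium formate in methanol would give 14, where the route is rejoined.

**Step 2.** The enolate of 4 may decompose (self-condensation or rearrangement of the benzyloxy-substituted carbanion) before it captures the electron-rich and therefore sluggish acyl imidazolide, or the product enolate may be acylated on oxygen. The fallback forms the same carbon–carbon bond at the aldehyde oxidation level and sets out from 4. Its lithium enolate would add at −78 °C to 3,4-bis(allyloxy)benzaldehyde F7 (from commercial 3,4-dihydroxybenzaldehyde, allyl bromide and K2CO3) to give methyl 2-(benzyloxy)-3-hydroxy-3-[3,4-bis(allyloxy)phenyl]propanoate F8 as a mixture of diastereomers whose configuration is irrelevant. Oxidation with Dess–Martin periodinane would give 6, where the route is rejoined.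

## Further compounds

F1 | step 6 | 2-iodo-3,5-bis(benzyloxy)phenol | Oc1cc(OCc2ccccc2)cc(OCc2ccccc2)c1I
F2 | step 6 | methyl (E)-2-(benzyloxy)-3-[3,5-bis(benzyloxy)-2-iodophenoxy]-3-[3,4-bis(allyloxy)phenyl]acrylate | COC(=O)/C(OCc1ccccc1)=C(\Oc1cc(OCc2ccccc2)cc(OCc2ccccc2)c1I)c1ccc(OCC=C)c(OCC=C)c1
F3 | step 4 | 2-(benzyloxy)-1-[3,4-bis(allyloxy)phenyl]ethan-1-one | O=C(COCc1ccccc1)c1ccc(OCC=C)c(OCC=C)c1
F4 | step 4 | 2-(benzyloxy)-3-chloro-3-[3,4-bis(allyloxy)phenyl]acrylaldehyde (E/Z mixture) | O=CC(OCc1ccccc1)=C(Cl)c1ccc(OCC=C)c(OCC=C)c1
F5 | step 4 | 2-(benzyloxy)-3-[3,5-bis(benzyloxy)phenoxy]-3-[3,4-bis(allyloxy)phenyl]acrylaldehyde (E/Z mixture) | O=CC(OCc1ccccc1)=C(Oc1cc(OCc2ccccc2)cc(OCc2ccccc2)c1)c1ccc(OCC=C)c(OCC=C)c1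
F6 | step 8 | 3,5,7-tris(benzyloxy)-2-{3,4-bis[(2,2,2-trichloroethoxy)sulfonyloxy]phenyl}chromen-4-one | O=c1c(OCc2ccccc2)c(-c2ccc(OS(=O)(=O)OCC(Cl)(Cl)Cl)c(OS(=O)(=O)OCC(Cl)(Cl)Cl)c2)oc2cc(OCc3ccccc3)cc(OCc3ccccc3)c12
F7 | step 2 | 3,4-bis(allyloxy)benzaldehyde | O=Cc1ccc(OCC=C)c(OCC=C)c1
F8 | step 2 | methyl 2-(benzyloxy)-3-hydroxy-3-[3,4-bis(allyloxy)phenyl]propanoate (diastereomer mixture) | COC(=O)C(OCc1ccccc1)C(O)c1ccc(OCC=C)c(OCC=C)c1
A1 | alternative 1 | 3-benzyloxy-5,7-dihydroxy-2-[3,4-bis(methoxymethoxy)phenyl]chromen-4-one | O=c1c(OCc2ccccc2)c(-c2ccc(OCOC)c(OCOC)c2)oc2cc(O)cc(O)c12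
A2 | alternative 1 | methyl 8-(benzyloxy)-9-[3,4-bis(methoxymethoxy)phenyl]-3,5,7,9-tetraoxononanoate | COC(=O)CC(=O)CC(=O)CC(=O)C(OCc1ccccc1)C(=O)c1ccc(OCOC)c(OCOC)c1
A3 | alternative 2 | 3-benzyloxy-5-hydroxy-7-(triisopropylsilyloxy)-2-[3,4-bis(methoxymethoxy)phenyl]chromen-4-one | O=c1c(OCc2ccccc2)c(-c2ccc(OCOC)c(OCOC)c2)oc2cc(O[Si](C(C)C)(C(C)C)C(C)C)cc(O)c12
A4 | alternative 2 | 3-(benzyloxy)-6-(2-diazoacetyl)-2-[3,4-bis(methoxymethoxy)phenyl]-4H-pyran-4-one | [N-]=[N+]=CC(=O)c1cc(=O)c(OCc2ccccc2)c(-c2ccc(OCOC)c(OCOC)c2)o1
A5 | alternative 2 | (triisopropylsilyloxy)acetylene | C#CO[Si](C(C)C)(C(C)C)C(C)C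
A6 | alternative 3 | 5,7-bis(benzyloxy)-2-[3,4-bis(methoxymethoxy)phenyl]chromen-4-one | O=c1cc(-c2ccc(OCOC)c(OCOC)c2)oc2cc(OCc3ccccc3)cc(OCc3ccccc3)c12
A7 | alternative 3 | 2-iodo-3,5-bis(benzyloxy)phenol | Oc1cc(OCc2ccccc2)cc(OCc2ccccc2)c1I
A8 | alternative 3 | 4-ethynyl-1,2-bis(methoxymethoxy)benzene | C#Cc1ccc(OCOC)c(OCOC)c1
A9 | alternative 3 | carbon monoxide | [C-]#[O+]
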